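**Adding up.** Adding the columns is the easy step. At the last reading the dawn run sums to 99.8% of the charge and the summer run to 100%, so the four shares can be balanced against each other. We call substrate plus intermediate the pool. Substrate is the limiting reagent, charged below the reagent in both runs.

in all of them: substrate 0.050 M

| run | reagent | remark | time |
|---|---|---|---|
| dawn | 0.081 M | run made earlier |  |
| summer | 0.22 M | run made earlier |  |
| east | 0.120 M |  | 20 h |
| south-west | 0.190 M |  | 20 h |
| south-east | 0.280 M |  | 20 h |

| run | time / h | side product / % | intermediate / % | target / % | substrate / % |
|---|---|---|---|---|---|
| dawn | 2.00 | 7.0 | 15.3 | 9.2 | 67.4 |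
| dawn | 5.00 | 28.3 | 11.4 | 11.4 | 48.8 |
| dawn | 10.0 | 53.1 | 6.6 | 12.5 | 28.8 |
| dawn | 15.0 | 68.2 | 3.7 | 11.6 | 16.3 |
| summer | 2.00 | 10.2 | 28.2 | 18.5 | 40.6 |
| summer | 5.00 | 34.5 | 16.4 | 27.9 | 22.6 |
| summer | 10.0 | 57.1 | 6.1 | 26.5 | 10.1 |
| summer | 15.0 | 65.8 | 2.9 | 27.0 | 4.5 |

(each reading ± 0.5 percentage points)

- which of these there is most of at the end, counted by the substrate in it, east (substrate / side product / intermediate / target)
- which of these there is most of at the end, counted by the substrate in it, south-west (substrate / side product / intermediate / target)
- which of these there is most of at the end, counted by the substrate in it, south-east (substrate / side product / intermediate / target)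
- how much there is at the end of the one of these that leads, in percent of the substrate charged: east
- how much there is at the end of the one of these that leads, in percent of the substrate charged: south-west
- how much there is at the end of the one of these that leads, in percent of the substrate charged: south-east

**Two ways.** We want the turnovers of the pool per hour. The first way reads the fall of the pool: in the dawn run it goes from 60.2% at 5.00 h to 20.0% at 15.0 h, and the logarithm of that ratio per hour is 0.110 h⁻¹. The summer run gives 0.166 h⁻¹. The second way reads another column: side product gained over the same hours, divided by the hours and the mean pool. It gives 0.106 h⁻¹ for dawn and 0.159 h⁻¹ for summer, so the two ways agree closely over these hours.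

**The cheat.** Before that time they part. By 5.00 h the summer pool has lost 61.0% of the charge, yet side product holds 34.5% and target 27.9%, so the early fall counts target-making too. From that time the target readings average 27.1% in the summer run and 11.8% in the dawn run. We therefore count turnovers from 5.00 h onward.

**East reckoned.** East lies 0.281 of the way from dawn to summer in reagent. On a straight line, its pool constant, the turnovers of the pool per hour, is 0.126 h⁻¹. On the same line we reckon its pool at 5.00 h as 54.3%, and 1.89 turnovers leave 8.21% at 20 h. With target at 16.1%, side product takes the remainder, 75.7%, more than target.

**Other flasks.** The same line gives us 0.784 of the way and 71.9% side product for south-west. South-east, with reagent above the summer run, is an extrapolation: 1.43 of the way and 64.5% side product.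

**The forecast.** The forecast gives east side product at 75%, south-west side product at 72% and south-east side product at 67.5%, saying “Side product therefore leads in all three, by difference”, and its south-east number stands above ours.

**The result.** East ends with side product leading at 76.8%, south-west with side product at 72.6%, and south-east with side product at 66.8%.

    substrate + target → side product (k = 10.8 M⁻¹ h⁻¹)
    intermediate ⇌ target + released group (K = 0.0653 M, k = 0.388 h⁻¹)
    released group → by-product carried off (k = 0.206 h⁻¹)
    substrate + reagent ⇌ intermediate (K = 3.60 M⁻¹, k = 24.0 M⁻¹ h⁻¹)

East holds 16.6% target, and its pool reads 6.63% against our 8.21%. The same east flask read at 30 h is the further case. At 0.126 h⁻¹, another 1.26 turnovers from 6.63% leave 1.88%, and that flask holds 1.87% as substrate and intermediate.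

The readings are simulated for substances that don't exist; the scatter is artificial.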